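## Analysis of the target

The target is the aryl ether between the 7-hydroxyl of scopoletin and C11 of a bicyclic drimane diol. Drimane numbering is used throughout: ring A is C1–C5 with C10, ring B is C5–C10, C11 sits on C9, and the methyl groups sit on C4 (two), C8 and C10; coumarin atoms are primed. The decalin is trans-fused (H5 anti to the C10 methyl) and carries a gem-dimethyl group at C4, a secondary hydroxyl at C3, a trisubstituted C7=C8 alkene and the CH2OAr arm on C9. The four stereocentres are (3S,5S,9S,10R). H9 lies on the face of the C10 methyl, so the C9 arm is anti to that methyl, and the C3 hydroxyl is axial, syn to H5. Both are the less stable epimers, so neither can be reached by equilibration. Sensitive groups are the coumarin lactone (hydride, strong base), the 7,8-alkene, which acid can move to the 8,9-position, and C9, which would epimerise or conjugate if C11 were a carbonyl next to that alkene. The difficulty lies in the three contiguous congested carbons C4, C5 and C10, the two contra-thermodynamic centres, and an etherification at a β-branched primary carbon. The strategy rests on ring B: with a masked ketone at C7, the bonds C5–C10 and C8–C9 join a C5–C8 diene to a C9–C10 alkene. Because C1–C4 tether the two, ring A closes in the same event, C3 on the tether relays absolute configuration, and the C7 oxygen later allows C9 to be reset.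

## Retrosynthetic reasoning

**C11–O ether.** The last bond to be made is C11–O7′. Cutting it gives diol 23 and coumarin 24, which is bought with its ring, methoxy group and lactone complete. The cut is made last because the lactone would not survive the hydride and borane steps the terpenoid half needs. The forward reaction must etherify the primary C11 hydroxyl and leave the axial, neopentyl C3 hydroxyl alone; a Mitsunobu reaction does this by steric discrimination.

**C3 configuration.** The axial alcohol of 23 is traced to ketone 21 and, through 20, to the equatorial silyl ether 19. Inversion by substitution next to the quaternary C4 is not credible. An oxidation–reduction pair is, because a bulky hydride approaches a 4,4-dimethyl-3-ketone along the equatorial path and leaves the hydroxyl axial. The gain is that C3 can be carried as (R), the configuration the ring-forming step needs.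

**C9, the 7,8-alkene and the C7 oxygen.** Compound 19 is derived from tosylhydrazone 16 of enone 15 by reductive 1,3-transposition. Hydride adds to C7, loss of sulfinate gives allylic diazene 18, and its retro-ene loss of nitrogen moves the double bond from 8,9 to 7,8 and hands a hydrogen to C9 on the face from which nitrogen leaves. One operation removes the C7 oxygen, places the alkene and sets C9 by intramolecular delivery on the hindered face, which no external reagent would choose.

**C8=C9 unsaturation.** Enone 15 comes from ketone 13 by dehydrogenation through the more substituted enol ether 14, and 13 from keto alcohol 12 by acetylation. Since C8 and C9 both become trigonal here, their configurations in earlier intermediates need no control.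

**Both rings.** Ketone 12 is the reduced and hydrolysed form of cycloadduct 10. In 10 the bonds C5–C10 and C8–C9 are cut together, which opens both rings and leads to acyclic trienal 9. No other pair of bonds removes two rings, the quaternary C10 and the C5 stereocentre at once while also leaving a carbonyl equivalent at C7. The forward reaction has to give the trans fusion and the (5S,10R) sense from the single stereocentre at C3.

**Functional-group order before the cycloaddition.** Trienal 9 goes back to allylic alcohol 8 and methyl ester 7, and removal of both silyl groups from 7 gives hydroxy enone 6. The dienol ether is made while C11 is still an ester, which cannot be silylated, so the diene is never generated beside an enolisable enal. Reduction and allylic oxidation then give the aldehyde without touching the silyl enol ether.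

**C5=C6 alkene.** The (E)-enone of 6 is cut at C5=C6 into terminal alkene 4 and vinyl ketone 5 (cross-metathesis). This is safe only because C9=C10 in 4 belongs to an enoate. An allylic ester at C11 would leave a trisubstituted alkene able to close a cyclohexene onto the ruthenium alkylidene; the electron-poor, β,β-disubstituted enoate does not engage. That is why the route starts from the conjugated ester 1.

**C3–C4 bond.** Alcohol 4 is cut between C3 and C4 into aldehyde 2 and allene 3. An iridium-catalysed reverse prenylation makes this bond, brings in the gem-dimethyl and vinyl groups, and sets C3, the only centre that depends on a chiral catalyst.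

**Aldehyde 2.** It is the ozonolysis product of the 6,7-alkene of 1; the conjugated 2,3-alkene, which carries the (E) geometry of the dienophile, is left alone.

## Alternatives that were turned down

**Alternative 1:** Ring A is opened at C3–C4. The substrate would be the 6,6-dialkylated carvone-type enone A1. An iron hydride made in the flask from Fe(acac)3 and a silane transfers a hydrogen atom to the isopropenyl group; the tertiary C4 radical adds to the tethered aldehyde carbon and closes ring A, giving hydroxy enone A2.
- For: C5 comes from the chiral pool and C10 from alkylation anti to the isopropenyl group, so no chiral catalyst is needed. Ring B with its alkene and C8 methyl is present from the start, and the gem-dimethyl group and the C3 oxygen arrive in the key step. It reaches a decalin in fewer steps than the chosen route; on these points it is stronger.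
- Against: A2 stops one carbon short, with C9 a ketone between the quaternary C10 and the enone carbon C8. C11 has to be added there, and H9 has to end on the face of the C10 methyl. External reagents approach anti to that methyl and give the wrong epimer, and there is no C7 oxygen to deliver hydrogen from inside. The alkoxy radical formed by addition to C=O fragments back unless trapped quickly, the enone of A1 competes for the hydrogen atom, and the C3 configuration is not predictable.
- Comparison: the chosen route is longer to the decalin, but it has C11 in place from the first step and a built-in way to set C9.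

**Alternative 2:** The cut lies in the coumarin, at the arene bond C4a′–C8a′. Heating the 4-alkenyl-4-hydroxycyclobutenone A3 opens the four-membered ring to a dienylketene, which closes by 6π-electrocyclisation and tautomerises to hydroquinone A4.
- For: the terpenyl alcohol would be attached to a squarate ester by addition–elimination at an sp2 carbon, which avoids substitution at the hindered C11. On this one point it is stronger than the Mitsunobu step. The substitution pattern of the arene is unambiguous.
- Against: from A4 the two phenols must still be told apart, the acetal unmasked, two carbons added and the lactone closed, with an air-sensitive hydroquinone and an acid step near the 7,8-alkene. All of this rebuilds what 24 supplies. The complete terpenoid alcohol must exist first, so nothing about the decalin is solved.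
- Comparison: it adds about six steps after the terpenoid is made; the chosen route spends its steps on the decalin.

**Alternative 3:** The cut is C4′–C4a′ of the pyranone ring. A cationic monovalent gold complex such as Ph3PAuNTf2 activates the alkyne of aryl propiolate A5; the arene carbon para to the terpenyloxy group attacks, and protodeauration gives A6, the C3 silyl ether of the target.
- For: the ring closure is mild and catalytic, position and electronics agree on the regiochemistry, and only a desilylation follows.
- Against: A5 needs a phenol that already carries the terpenyl ether, so the hindered C11–O bond must be made anyway, to a phenol no better than 24, and then esterified. Aryl propiolates are labile acylating agents, and the Lewis-acidic gold with traces of strong acid can move the 7,8-alkene.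
- Comparison: it is as convergent as the chosen end game but three or four steps longer, and it too says nothing about the decalin.

Key step: step 7

Assumption 1: the (R)-SEGPHOS-modified iridium catalyst is taken to add the tert-prenyl group to the Si face of aldehyde 2 and so give (6R)-4; if the sense proves opposite, (S)-SEGPHOS is used.
Assumption 2: methyl geranate 1 is used as the pure (2E) isomer, since its geometry becomes that of the dienophile.

## Route

Step 1
Reactants: 1 methyl (2E)-3,7-dimethylocta-2,6-dienoate (methyl geranate)
Product: 2 methyl (2E)-3-methyl-6-oxohex-2-enoate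
Conditions: O3, CH2Cl2, −78 °C (Sudan Red 7B end point); Me2S, −78 °C → rt
Reagents that add atoms: ozone, [O-][O+]=O
Why: Chemoselective ozonolysis with reductive work-up: the trialkyl 6,7-alkene is electron-rich and the 2,3-alkene is deactivated by the ester, so only the former should be cleaved and the (E) enoate is kept.

Step 2
Reactants: 2 methyl (2E)-3-methyl-6-oxohex-2-enoate; 3 3-methylbuta-1,2-diene (1,1-dimethylallene)
Product: 4 methyl (2E,6R)-6-hydroxy-3,7,7-trimethylnona-2,8-dienoate
Conditions: [Ir(cod)Cl]2 (2.5 mol%), (R)-SEGPHOS (5 mol%), 4-cyano-3-nitrobenzoic acid (10 mol%), Cs2CO3 (20 mol%), i-PrOH (2 equiv), toluene, 60 °C, sealed tube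
Reagents that add atoms: none
Why: Iridium-catalysed transfer-hydrogenative carbonyl reverse prenylation: the iridium hydride formed from isopropanol hydrometalates the allene, and the resulting 1,1-dimethylallyl iridium adds to the aldehyde through a closed chair at its substituted terminus. The chiral bisphosphine sets C3 (chain C6) as (R), and the enoate is inert under these conditions.

Step 3
Reactants: 4 methyl (2E,6R)-6-hydroxy-3,7,7-trimethylnona-2,8-dienoate; 5 pent-1-en-3-one (ethyl vinyl ketone)
Product: 6 methyl (2E,6R,8E)-6-hydroxy-3,7,7-trimethyl-10-oxododeca-2,8-dienoate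
Conditions: 5 (5 equiv), second-generation Hoveyda–Grubbs catalyst RuCl2(H2IMes)(=CH-C6H4-2-O-i-Pr) (5–10 mol%), CH2Cl2, 40 °C, argon sparge
Reagents that add atoms: none
Why: Olefin cross-metathesis between a hindered terminal alkene that does not homodimerise and an electron-poor vinyl ketone used in excess; the (E)-enone is the thermodynamic product. The trisubstituted enoate alkene is too electron-poor and hindered to enter ring-closing metathesis.

Step 4
Reactants: 6 methyl (2E,6R,8E)-6-hydroxy-3,7,7-trimethyl-10-oxododeca-2,8-dienoate
Product: 7 methyl (2E,6R,8E,10Z)-6,10-bis[(tert-butyldimethylsilyl)oxy]-3,7,7-trimethyldodeca-2,8,10-trienoate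
Conditions: TBSOTf (2.6 equiv), Et3N (4 equiv), CH2Cl2, −78 → 0 °C
Reagents that add atoms: tert-butyldimethylsilyl trifluoromethanesulfonate, CC(C)(C)[Si](C)(C)OS(=O)(=O)C(F)(F)F
Why: Silyl triflate with amine base silylates the hindered secondary alcohol and, by soft enolisation of the ethyl ketone, forms the 2-silyloxy diene; the (Z) enol ether, with methyl cis to oxygen, is the usual outcome. The methyl ester is not enolised under these conditions.

Step 5
Reactants: 7 methyl (2E,6R,8E,10Z)-6,10-bis[(tert-butyldimethylsilyl)oxy]-3,7,7-trimethyldodeca-2,8,10-trienoate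
Product: 8 (2E,6R,8E,10Z)-6,10-bis[(tert-butyldimethylsilyl)oxy]-3,7,7-trimethyldodeca-2,8,10-trien-1-ol
Conditions: i-Bu2AlH (2.5 equiv), CH2Cl2, −78 °C; aq. potassium sodium tartrate
Reagents that add atoms: none
Why: 1,2-Reduction of an α,β-unsaturated ester to the allylic alcohol by an aluminium hydride; silyl ethers and silyl enol ethers are inert to it, and the neutral tartrate work-up preserves the enol ether.

Step 6
Reactants: 8 (2E,6R,8E,10Z)-6,10-bis[(tert-butyldimethylsilyl)oxy]-3,7,7-trimethyldodeca-2,8,10-trien-1-ol
Product: 9 (2E,6R,8E,10Z)-6,10-bis[(tert-butyldimethylsilyl)oxy]-3,7,7-trimethyldodeca-2,8,10-trienal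
Conditions: MnO2 (20 equiv), CH2Cl2, rt
Reagents that add atoms: none
Why: Allylic oxidation with activated manganese dioxide is neutral and selective for the allylic alcohol, so the (E) geometry and the acid-labile dienol ether should be retained.

Step 7
Reactants: 9 (2E,6R,8E,10Z)-6,10-bis[(tert-butyldimethylsilyl)oxy]-3,7,7-trimethyldodeca-2,8,10-trienal
Product: 10 (3R,5S,8S,9R,10R)-3,7-bis[(tert-butyldimethylsilyl)oxy]drim-6-en-11-al
Conditions: toluene (0.01 M), BHT (0.1 equiv), N,O-bis(trimethylsilyl)acetamide (0.2 equiv), 170 °C, sealed tube
Reagents that add atoms: none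
Why: A concerted, asynchronous, suprafacial [4+2] cycloaddition joins the 2-silyloxy diene C5=C6–C7=C8 to the enal alkene C9=C10; the closest known class is the thermal type 1 intramolecular Diels–Alder reaction of 1,7,9-decatrienes with the activating group on the terminal carbon of an (E)-dienophile. Ring B is the cyclohexene of the cycloadduct, made by both new bonds (C5–C10 and C8–C9); ring A is closed by the C5–C10 bond alone, with the four-carbon tether C1–C4 folded as a chair. C5 and C10 are set by the endo-formyl transition state, in which the (E) geometry holds the tether exo and puts the C10 methyl anti to H5 (trans fusion). C9 follows from retention of the dienophile geometry (formyl cis to the C10 methyl) and C8 from the (Z) enol ether, whose outside methyl ends cis to the formyl group; both centres are erased in steps 10–12, so only the fusion and the facial sense have to be right. The absolute sense comes from C3: the silyloxy group lies equatorial in the chair, which with (3R) leads to (5S,10R). The tether, not polarisation, fixes the regiochemistry (the enol ether carbon C8 must bond to the enal α-carbon), so the reaction is driven by heat, and the dilute, acid-free medium protects the silyl enol ether and the enal geometry. Cis-fused isomers and the trans isomer with an axial C3 silyloxy group are diastereomers of 10 and are removed here or at 12.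

Step 8
Reactants: 10 (3R,5S,8S,9R,10R)-3,7-bis[(tert-butyldimethylsilyl)oxy]drim-6-en-11-al
Product: 12 (3R,5S,8S,9R,10R)-3-[(tert-butyldimethylsilyl)oxy]-11-hydroxydriman-7-one, via enol ether alcohol 11 (not isolated)
Conditions: i-Bu2AlH (1.3 equiv), CH2Cl2, −78 °C; then 1 M HCl, THF, 0 °C → rt
Reagents that add atoms: none
Why: The aldehyde is reduced while the C7 ketone is still masked as its silyl enol ether, and dilute acid then hydrolyses the enol ether by protonation at C6. The hindered C3 silyl ether should survive, and any epimerisation at C8 is harmless because C8 becomes trigonal in step 10.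

Step 9
Reactants: 12 (3R,5S,8S,9R,10R)-3-[(tert-butyldimethylsilyl)oxy]-11-hydroxydriman-7-one
Product: 13 (3R,5S,8S,9R,10R)-3-[(tert-butyldimethylsilyl)oxy]-7-oxodriman-11-yl acetate
Conditions: Ac2O, pyridine, DMAP (cat.), CH2Cl2, rt
Reagents that add atoms: acetic anhydride, CC(=O)OC(C)=O
Why: Standard nucleophile-catalysed acetylation of the primary alcohol; the acetate is orthogonal to the C3 silyl ether and protects C11 through the C3 oxidation.

Step 10
Reactants: 13 (3R,5S,8S,9R,10R)-3-[(tert-butyldimethylsilyl)oxy]-7-oxodriman-11-yl acetate
Product: 15 (3R,5S,10R)-3-[(tert-butyldimethylsilyl)oxy]-7-oxodrim-8-en-11-yl acetate, via trimethylsilyl enol ether 14 (not isolated)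
Conditions: TMSCl, NaI, Et3N, MeCN, rt; pentane extraction; then Pd(OAc)2 (1.1 equiv), MeCN, rt → 40 °C
Reagents that add atoms: none
Why: Iodotrimethylsilane with amine gives the thermodynamic, more substituted enol ether toward C8, which also relieves the syn 1,3 interaction of the C8 and C10 methyls. Saegusa–Ito oxidation follows: the divalent palladium enolate at C8 loses the syn axial H9 by β-hydride elimination on the face away from the C10 methyl, giving the tetrasubstituted enone.

Step 11
Reactants: 15 (3R,5S,10R)-3-[(tert-butyldimethylsilyl)oxy]-7-oxodrim-8-en-11-yl acetate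
Product: 16 (3R,5S,10R)-3-[(tert-butyldimethylsilyl)oxy]-7-[2-(4-methylbenzenesulfonyl)hydrazinylidene]drim-8-en-11-yl acetate
Conditions: TsNHNH2 (1.5 equiv), AcOH (cat.), EtOH, 70 °C
Reagents that add atoms: 4-methylbenzenesulfonohydrazide, Cc1ccc(cc1)S(=O)(=O)NN
Why: Acid-catalysed condensation of the enone with the sulfonyl hydrazide; the fully substituted β-carbon C9 blocks conjugate addition, so only the hydrazone should form.

Step 12
Reactants: 16 (3R,5S,10R)-3-[(tert-butyldimethylsilyl)oxy]-7-[2-(4-methylbenzenesulfonyl)hydrazinylidene]drim-8-en-11-yl acetate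
Product: 19 (3R,5S,9S,10R)-3-[(tert-butyldimethylsilyl)oxy]drim-7-en-11-yl acetate, via N-boryl allylic hydrazine 17 (not isolated), via allylic diazene 18 (not isolated)
Conditions: catecholborane (3 equiv), CHCl3, 0 °C → rt; then NaOAc·3H2O (5 equiv), 60 °C
Reagents that add atoms: none
Why: Reductive 1,3-transposition of an α,β-unsaturated tosylhydrazone: the borane delivers hydride to C7 along the axial path, anti to the C10 methyl, so nitrogen sits on the methyl face. Loss of sulfinate gives the diazene, whose retro-ene loss of nitrogen moves the alkene to C7=C8 and puts hydrogen on C9 from that same face. H9 therefore ends syn to the C10 methyl, as known for steroidal 4-en-3-one tosylhydrazones, which give the 5β-3-ene.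

Step 13
Reactants: 19 (3R,5S,9S,10R)-3-[(tert-butyldimethylsilyl)oxy]drim-7-en-11-yl acetate
Product: 20 (3R,5S,9S,10R)-3-hydroxydrim-7-en-11-yl acetate
Conditions: 48% aq. HF, MeCN (1:19), rt
Reagents that add atoms: none
Why: Fluoride-driven cleavage of the hindered secondary silyl ether in a weakly acidic medium that leaves the primary acetate in place and is too mild to move the trisubstituted alkene.

Step 14
Reactants: 20 (3R,5S,9S,10R)-3-hydroxydrim-7-en-11-yl acetate
Product: 21 (5S,9S,10R)-3-oxodrim-7-en-11-yl acetate
Conditions: Dess–Martin periodinane, NaHCO3, CH2Cl2, rt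
Reagents that add atoms: none
Why: Buffered hypervalent-iodine oxidation of the secondary alcohol; the conditions are neutral, so the alkene and C9 are not disturbed.

Step 15
Reactants: 21 (5S,9S,10R)-3-oxodrim-7-en-11-yl acetate
Product: 23 (3S,5S,9S,10R)-drim-7-ene-3,11-diol, via axial alcohol acetate 22 (not isolated)
Conditions: LiBH(s-Bu)3 (1.5 equiv), THF, −78 °C; then MeOH, 3 M NaOH, 30% H2O2, 0 °C → rt
Reagents that add atoms: none
Why: The bulky trialkylborohydride attacks the 4,4-dimethyl-3-ketone along the equatorial path and leaves the hydroxyl axial, syn to H5, which is (3S). The alkaline peroxide work-up oxidises the borane and saponifies the primary acetate in the same flask.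

Step 16
Reactants: 23 (3S,5S,9S,10R)-drim-7-ene-3,11-diol; 24 7-hydroxy-6-methoxy-2H-chromen-2-one (scopoletin)
Product: 25 7-{[(3S,5S,9S,10R)-3-hydroxydrim-7-en-11-yl]oxy}-6-methoxy-2H-chromen-2-one
Conditions: 24 (1.5 equiv), PPh3, DIAD, THF, 0 → 40 °C
Reagents that add atoms: none
Why: Mitsunobu etherification: the acidic phenol protonates the betaine and displaces the alkoxyphosphonium at the primary C11. The axial C3 hydroxyl, flanked by the quaternary C4, is too hindered to be activated, and no stereocentre is involved.

## Compound list

1 | methyl (2E)-3,7-dimethylocta-2,6-dienoate (methyl geranate) | CC(C)=CCC/C(C)=C/C(=O)OC | starting material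
2 | methyl (2E)-3-methyl-6-oxohex-2-enoate | O=CCC/C(C)=C/C(=O)OC | intermediate
3 | 3-methylbuta-1,2-diene (1,1-dimethylallene) | CC(C)=C=C | starting material
4 | methyl (2E,6R)-6-hydroxy-3,7,7-trimethylnona-2,8-dienoate | COC(=O)/C=C(\C)CC[C@@H](O)C(C)(C)C=C | intermediate
5 | pent-1-en-3-one (ethyl vinyl ketone) | CCC(=O)C=C | starting material
6 | methyl (2E,6R,8E)-6-hydroxy-3,7,7-trimethyl-10-oxododeca-2,8-dienoate | COC(=O)/C=C(\C)CC[C@@H](O)C(C)(C)/C=C/C(=O)CC | intermediate
7 | methyl (2E,6R,8E,10Z)-6,10-bis[(tert-butyldimethylsilyl)oxy]-3,7,7-trimethyldodeca-2,8,10-trienoate | COC(=O)/C=C(\C)CC[C@@H](O[Si](C)(C)C(C)(C)C)C(C)(C)/C=C/C(O[Si](C)(C)C(C)(C)C)=C/C | intermediate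
8 | (2E,6R,8E,10Z)-6,10-bis[(tert-butyldimethylsilyl)oxy]-3,7,7-trimethyldodeca-2,8,10-trien-1-ol | OC/C=C(\C)CC[C@@H](O[Si](C)(C)C(C)(C)C)C(C)(C)/C=C/C(O[Si](C)(C)C(C)(C)C)=C/C | intermediate
9 | (2E,6R,8E,10Z)-6,10-bis[(tert-butyldimethylsilyl)oxy]-3,7,7-trimethyldodeca-2,8,10-trienal (cycloaddition precursor) | O=C/C=C(\C)CC[C@@H](O[Si](C)(C)C(C)(C)C)C(C)(C)/C=C/C(O[Si](C)(C)C(C)(C)C)=C/C | intermediate
10 | (3R,5S,8S,9R,10R)-3,7-bis[(tert-butyldimethylsilyl)oxy]drim-6-en-11-al (trans-decalin; formyl, C8 methyl and C10 methyl on one face; C3 silyloxy equatorial) | O=C[C@@H]1[C@H](C)C(O[Si](C)(C)C(C)(C)C)=C[C@@H]2C(C)(C)[C@H](O[Si](C)(C)C(C)(C)C)CC[C@]21C | intermediate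
11 | (3R,5S,8S,9R,10R)-3,7-bis[(tert-butyldimethylsilyl)oxy]drim-6-en-11-ol | OC[C@@H]1[C@H](C)C(O[Si](C)(C)C(C)(C)C)=C[C@@H]2C(C)(C)[C@H](O[Si](C)(C)C(C)(C)C)CC[C@]21C | intermediate (not isolated)
12 | (3R,5S,8S,9R,10R)-3-[(tert-butyldimethylsilyl)oxy]-11-hydroxydriman-7-one (C8 drawn as formed in step 7) | OC[C@@H]1[C@H](C)C(=O)C[C@@H]2C(C)(C)[C@H](O[Si](C)(C)C(C)(C)C)CC[C@]21C | intermediate
13 | (3R,5S,8S,9R,10R)-3-[(tert-butyldimethylsilyl)oxy]-7-oxodriman-11-yl acetate | CC(=O)OC[C@@H]1[C@H](C)C(=O)C[C@@H]2C(C)(C)[C@H](O[Si](C)(C)C(C)(C)C)CC[C@]21C | intermediate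
14 | (3R,5S,9S,10R)-3-[(tert-butyldimethylsilyl)oxy]-7-[(trimethylsilyl)oxy]drim-7-en-11-yl acetate (C9 spatially as in 13; the descriptor changes with the ring alkene) | CC(=O)OC[C@@H]1C(C)=C(O[Si](C)(C)C)C[C@@H]2C(C)(C)[C@H](O[Si](C)(C)C(C)(C)C)CC[C@]21C | intermediate (not isolated)
15 | (3R,5S,10R)-3-[(tert-butyldimethylsilyl)oxy]-7-oxodrim-8-en-11-yl acetate | CC(=O)OCC1=C(C)C(=O)C[C@@H]2C(C)(C)[C@H](O[Si](C)(C)C(C)(C)C)CC[C@]21C | intermediate
16 | (3R,5S,10R)-3-[(tert-butyldimethylsilyl)oxy]-7-[2-(4-methylbenzenesulfonyl)hydrazinylidene]drim-8-en-11-yl acetate (C=N geometry not defined) | CC(=O)OCC1=C(C)C(=NNS(=O)(=O)c3ccc(C)cc3)C[C@@H]2C(C)(C)[C@H](O[Si](C)(C)C(C)(C)C)CC[C@]21C | intermediate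
17 | (3R,5S,7R,10R)-7-[1-(1,3,2-benzodioxaborol-2-yl)-2-(4-methylbenzenesulfonyl)hydrazinyl]-3-[(tert-butyldimethylsilyl)oxy]drim-8-en-11-yl acetate (nitrogen on the C10-methyl face) | CC(=O)OCC1=C(C)[C@H](N(B3Oc4ccccc4O3)NS(=O)(=O)c3ccc(C)cc3)C[C@@H]2C(C)(C)[C@H](O[Si](C)(C)C(C)(C)C)CC[C@]21C | intermediate (not isolated)
18 | (3R,5S,7R,10R)-3-[(tert-butyldimethylsilyl)oxy]-7-diazenyldrim-8-en-11-yl acetate | CC(=O)OCC1=C(C)[C@H](N=N)C[C@@H]2C(C)(C)[C@H](O[Si](C)(C)C(C)(C)C)CC[C@]21C | intermediate (not isolated)
19 | (3R,5S,9S,10R)-3-[(tert-butyldimethylsilyl)oxy]drim-7-en-11-yl acetate (H9 syn to the C10 methyl) | CC(=O)OC[C@H]1C(C)=CC[C@@H]2C(C)(C)[C@H](O[Si](C)(C)C(C)(C)C)CC[C@]21C | intermediate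
20 | (3R,5S,9S,10R)-3-hydroxydrim-7-en-11-yl acetate (equatorial 3-OH) | CC(=O)OC[C@H]1C(C)=CC[C@@H]2C(C)(C)[C@H](O)CC[C@]21C | intermediate
21 | (5S,9S,10R)-3-oxodrim-7-en-11-yl acetate | CC(=O)OC[C@H]1C(C)=CC[C@@H]2C(C)(C)C(=O)CC[C@]21C | intermediate
22 | (3S,5S,9S,10R)-3-hydroxydrim-7-en-11-yl acetate (axial 3-OH) | CC(=O)OC[C@H]1C(C)=CC[C@@H]2C(C)(C)[C@@H](O)CC[C@]21C | intermediate (not isolated)
23 | (3S,5S,9S,10R)-drim-7-ene-3,11-diol | OC[C@H]1C(C)=CC[C@@H]2C(C)(C)[C@@H](O)CC[C@]21C | intermediate
24 | 7-hydroxy-6-methoxy-2H-chromen-2-one (scopoletin) | COc1cc2ccc(=O)oc2cc1O | starting material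
25 | 7-{[(3S,5S,9S,10R)-3-hydroxydrim-7-en-11-yl]oxy}-6-methoxy-2H-chromen-2-one (CNP0218138.1) | COc1cc2ccc(=O)oc2cc1OC[C@H]1C(C)=CC[C@@H]2C(C)(C)[C@@H](O)CC[C@]21C | target

## Step count and least certain steps

Total step count: 16. Longest linear sequence: 16 steps (1 → 25); compounds 3, 5 and 24 enter in single steps.

**Step 7 (key step).**
- What may go wrong: bond formation between the neopentyl C5 and the future quaternary C10 is slow, and the enol-ether polarisation does not help. The temperature needed may cause E/Z scrambling of the enal through its dienol, which feeds the cis-fused series. The endo and facial preferences may be modest because the C8 and C10 methyls end syn on ring B and the equatorial preference of the C3 silyloxy group next to the gem-dimethyl carbon is small.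
- Fallback: run the cycloaddition one oxidation level higher, on ester 7, which cannot isomerise through a dienol and tolerates 200–220 °C (1,2-dichlorobenzene, BHT). This should give the ester cycloadduct methyl (3R,5S,8S,9R,10R)-3,7-bis[(tert-butyldimethylsilyl)oxy]drim-6-en-11-oate F1. Reduction of F1 with i-Bu2AlH gives alcohol 11, and the acidic work-up of step 8 returns the route to 12, with steps 5 and 6 skipped. The price is a weaker endo preference, so more depends on separating isomers at 12.

**Step 3.**
- What may go wrong: slow or incomplete metathesis at the vinyl group on the quaternary carbon, with catalyst decay and vinyl ketone dimerisation taking over.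
- Fallback: from 4, silylation (TBSOTf, 2,6-lutidine) gives methyl (2E,6R)-6-[(tert-butyldimethylsilyl)oxy]-3,7,7-trimethylnona-2,8-dienoate F2. Lemieux–Johnson cleavage of the terminal alkene (OsO4 cat., NaIO4, 2,6-lutidine, dioxane/H2O; the enoate alkene is too electron-poor to compete) gives methyl (2E,6R)-6-[(tert-butyldimethylsilyl)oxy]-3,7,7-trimethyl-8-oxooct-2-enoate F3. Horner–Wadsworth–Emmons olefination with diethyl (2-oxobutyl)phosphonate and Ba(OH)2 gives methyl (2E,6R,8E)-6-[(tert-butyldimethylsilyl)oxy]-3,7,7-trimethyl-10-oxododeca-2,8-dienoate F4. Enol silylation of F4 (TBSOTf, Et3N) returns to 7.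

**Step 10.**
- What may go wrong: incomplete regiocontrol in forming the tetrasubstituted enol ether, or β-hydride loss toward the C8 methyl, which gives the exocyclic methylene ketone instead of the ring enone.
- Fallback: from 13, chlorination at the more substituted α-carbon (SO2Cl2, CCl4) gives the 8-chloro ketone F5. Dehydrochlorination with LiCl in DMF at 100 °C gives the conjugated ring enone 15.

**Step 12.**
- What may go wrong: hydride delivery to C7 from the face of the C10 methyl, which would put nitrogen on the other face and give the C9 epimer; or sluggish reduction of the hindered hydrazone.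

**Step 16.**
- What may go wrong: slow displacement at the β-branched C11 under Mitsunobu conditions, so that elimination toward C9 or alkylation of the reduced azodicarboxylate competes.
- Fallback: from 23, selective sulfonylation of the primary alcohol (TsCl, pyridine, 0 °C) gives (3S,5S,9S,10R)-3-hydroxydrim-7-en-11-yl 4-methylbenzenesulfonate F6. Displacement of F6 with 24 and Cs2CO3 in DMF at 60 °C gives 25.

## Further compounds

F1 | step 7 | methyl (3R,5S,8S,9R,10R)-3,7-bis[(tert-butyldimethylsilyl)oxy]drim-6-en-11-oate | COC(=O)[C@@H]1[C@H](C)C(O[Si](C)(C)C(C)(C)C)=C[C@@H]2C(C)(C)[C@H](O[Si](C)(C)C(C)(C)C)CC[C@]21C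
F2 | step 3 | methyl (2E,6R)-6-[(tert-butyldimethylsilyl)oxy]-3,7,7-trimethylnona-2,8-dienoate | COC(=O)/C=C(\C)CC[C@@H](O[Si](C)(C)C(C)(C)C)C(C)(C)C=C
F3 | step 3 | methyl (2E,6R)-6-[(tert-butyldimethylsilyl)oxy]-3,7,7-trimethyl-8-oxooct-2-enoate | COC(=O)/C=C(\C)CC[C@@H](O[Si](C)(C)C(C)(C)C)C(C)(C)C=O
F4 | step 3 | methyl (2E,6R,8E)-6-[(tert-butyldimethylsilyl)oxy]-3,7,7-trimethyl-10-oxododeca-2,8-dienoate | COC(=O)/C=C(\C)CC[C@@H](O[Si](C)(C)C(C)(C)C)C(C)(C)/C=C/C(=O)CC
F5 | step 10 | 8-chloro-3-[(tert-butyldimethylsilyl)oxy]-7-oxodriman-11-yl acetate (C3, C5, C9 and C10 as in 13; C8 not defined) | CC(=O)OC[C@@H]1C(C)(Cl)C(=O)C[C@@H]2C(C)(C)[C@H](O[Si](C)(C)C(C)(C)C)CC[C@]21C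
F6 | step 16 | (3S,5S,9S,10R)-3-hydroxydrim-7-en-11-yl 4-methylbenzenesulfonate | Cc1ccc(cc1)S(=O)(=O)OC[C@H]1C(C)=CC[C@@H]2C(C)(C)[C@@H](O)CC[C@]21C
A1 | alternative 1 | 3-[(1R,6R)-1,3-dimethyl-2-oxo-6-(prop-1-en-2-yl)cyclohex-3-en-1-yl]propanal | O=C1C(C)=CC[C@H](C(C)=C)[C@@]1(C)CCC=O
A2 | alternative 1 | (3S,5R,10R)-3-hydroxy-11-nordrim-7-en-9-one | O=C1C(C)=CC[C@@H]2C(C)(C)[C@@H](O)CC[C@]21C
A3 | alternative 2 | 3-{[(3S,5S,9S,10R)-3-[(tert-butyldimethylsilyl)oxy]drim-7-en-11-yl]oxy}-4-(3,3-diethoxyprop-1-en-1-yl)-4-hydroxycyclobut-2-en-1-one (carbinol centre and alkene geometry not defined) | CCOC(OCC)C=CC1(O)C(OC[C@H]2C(C)=CC[C@@H]3C(C)(C)[C@@H](O[Si](C)(C)C(C)(C)C)CC[C@]32C)=CC1=O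
A4 | alternative 2 | 2-{[(3S,5S,9S,10R)-3-[(tert-butyldimethylsilyl)oxy]drim-7-en-11-yl]oxy}-5-(diethoxymethyl)benzene-1,4-diol | Oc1cc(OC[C@H]2C(C)=CC[C@@H]3C(C)(C)[C@@H](O[Si](C)(C)C(C)(C)C)CC[C@]32C)c(O)cc1C(OCC)OCC
A5 | alternative 3 | 3-{[(3S,5S,9S,10R)-3-[(tert-butyldimethylsilyl)oxy]drim-7-en-11-yl]oxy}-4-methoxyphenyl prop-2-ynoate | C#CC(=O)Oc1ccc(OC)c(OC[C@H]2C(C)=CC[C@@H]3C(C)(C)[C@@H](O[Si](C)(C)C(C)(C)C)CC[C@]32C)c1
A6 | alternative 3 | 7-{[(3S,5S,9S,10R)-3-[(tert-butyldimethylsilyl)oxy]drim-7-en-11-yl]oxy}-6-methoxy-2H-chromen-2-one | COc1cc2ccc(=O)oc2cc1OC[C@H]1C(C)=CC[C@@H]2C(C)(C)[C@@H](O[Si](C)(C)C(C)(C)C)CC[C@]21C
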